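## Structural features

The target is an 8–5′-type neolignan built on a 2,3-dihydro-1-benzofuran. The benzo ring (ring A) is fused to the oxygen heterocycle at C3a and C7a and carries a methoxy group at C7 and an (E)-3-oxypropenyl chain at C5; the heterocycle bears the 4-hydroxy-3,5-dimethoxyphenyl ring (ring B) at C2 and the CH2O carbon C9 at C3. The C9 oxygen and the allylic oxygen at the end of the C5 chain are both acylated by 4-hydroxybenzoic acid, so the molecule ends with two identical esters and three free phenols. The only stereocentres are the neighbouring C2 and C3, (2S,3R), with the aryl group and the CH2O group trans on the five-membered ring, which is also the more stable arrangement. The fragile points are the O1–C2 bond (benzylic and para to the ring B oxygen, so it can reopen through a para-quinone methide once that phenol is free), the cinnamyl-type ester (easily ionised, and a substrate for zerovalent palladium and for hydride), and the oxidisable phenols. The carbon skeleton is simple; the real difficulty is absolute control at C3, relative control at C2, and an order of events in which the allylic ester and the free ring B phenol appear only at the very end. The key step exploits the fact that C2 is benzylic to ring B with its para oxygen: a cation at C2 is stabilised like a quinone methide, so O1–C2 can be closed by the ring A phenol oxygen on C7a from an open-chain precursor whose only stereocentre that matters is C3.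

## Logic of the disconnections

24 to 19 and 22 (through 23). The two acyl C–O bonds, at the C9 oxygen and at the allylic oxygen, are cut together because the two esters are identical and can be made in one operation; the three O–Si bonds of 23 are protecting-group cuts. This reduces the target to a diol and one acid, 22, which goes back to 20 by an O–Si cut. The forward demand is a non-acidic acylation that does not ionise the allylic alcohol, and a last deprotection mild enough for two esters and a ring that can open once the ring B phenol is free.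

19 to 17 (through 18). The C5–C(vinyl) bond is cut after the allylic alcohol has been traced back to an acrylate ester. The reason is that an aryl bromide passes untouched through the cationic ring closure, whereas an electron-rich cinnamyl alcohol would not. Ring A becomes a plain bromoarene. The forward demand is an E-selective Heck coupling on an electron-rich bromide with a free primary alcohol present, followed by a clean 1,2-reduction.

17 to 15 (key disconnection, through 16). The O1–C2 bond is cut. C2 can carry a cation that is delocalised onto the para oxygen of ring B, so the bond can be formed by the phenol oxygen of ring A without any activation of that oxygen. The cut removes the heterocycle and one stereocentre and leaves an acyclic 1,3-diol in which only C3 has to be controlled. The forward demand is ionisation without loss of a proton or of formaldehyde from the cation, and trans selectivity under reversible conditions.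

15 to 13 (through 14). The O–allyl bond on the ring A phenol and, as a functional-group change, the exocyclic N–acyl bond (CH2OH back to the acyl oxazolidinone) are cut. Here the precursor design is improved: the ring A phenol is carried as an allyl ether and not as an acetal. An acetal would need acid for its removal, which would ionise the benzylic carbinol in the same flask and release a formaldehyde equivalent next to a 1,3-diol and two electron-rich rings. The allyl ether is removed by zerovalent palladium under neutral conditions, so 15 is obtained as a single, defined (1S,2R) compound that first meets acid in step 9. The forward demands are allyl transfer that leaves the aryl bromide alone, and hydride cleavage of the auxiliary without epimerisation or retro-aldol reaction.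

13 to 8 and 10. The bond between the future C2 and C3 is cut as an aldol bond. This is where the absolute configuration enters: the auxiliary fixes the carbon that becomes C3, and the carbinol configuration is of no consequence later. The cut splits the skeleton into its ring A and ring B halves; 10 goes back to 9 by an O–Si cut. The forward demand is a Z-enolate and high facial control with an electron-rich, weakly electrophilic aldehyde.

8 to 5 and 6, and 5 to 1 (through 4 and 2). The N–acyl bond is cut to release the auxiliary 6 and the acid 5. The bond between the benzylic carbon and the carboxyl carbon of 5 is then cut, which leads through the nitrile 4 to the aldehyde 2 and, by an O–allyl cut, to 1. This uses a cheap aldehyde that already has the complete ring A substitution pattern. The forward demand is a one-carbon homologation of an ortho-substituted aldehyde that tolerates the aryl bromide and the allyl ether.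

## Other disconnections considered

Alternative 1: The cut is the C3–C3a bond, read backwards as a ring expansion. The trans ester A2, methyl (2S,3S)-5-bromo-7-methoxy-2-[3,5-dimethoxy-4-(methylsulfonyloxy)phenyl]-2,3-dihydro-1-benzofuran-3-carboxylate, would come from the flavanone A1, (2S)-6-bromo-8-methoxy-2-[3,5-dimethoxy-4-(methylsulfonyloxy)phenyl]chroman-4-one. In the forward step PhI(OAc)2 and H2SO4 in HC(OMe)3 would turn A1 into its enol ether, trivalent iodine would add at C3, and the ring A carbon would shift from the ketal carbon to C3 as iodobenzene leaves. The pyranone contracts and the former carbonyl carbon becomes the ester carbon C9.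
- In its favour: a skeletal C–C bond and the C3 centre are made at once, C9 arrives already oxygenated, the trans relation follows from a stereospecific shift and not from an equilibrium, and A1 is reached in very few steps without an auxiliary. In step count to the ring system it is the better plan.
- Against it here: the one stereocentre of A1 lies next to the ring oxygen and β to the ketone, so it can be lost by retro-oxa-Michael ring opening in the strong acid the step needs. An enantioselective entry to A1 is also less dependable than an auxiliary aldol.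
- The very electron-rich ring B could migrate from C2 in place of ring A, or be oxidised. That is why its phenol has to be a deactivating sulfonate, which must later be cleaved by a strong nucleophile in a molecule that by then holds esters or an allylic alcohol. The acidic orthoformate medium also rules out silyl ethers.
- Comparison: on structure the two plans are equal from A2 onwards (same bromide at C5, same Heck chemistry, one hydride step to C9–OH in each). On mechanism this is an irreversible oxidation with several competing channels, against a reversible ionisation in the chosen plan. The chosen plan is longer but keeps the absolute configuration safer.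

Alternative 2: The cuts are C3–C3a and the C9–O bond. The precursor would be the aryl iodide A3, 4-{[(1S)-1-[3,5-dimethoxy-4-(triisopropylsilyloxy)phenyl]prop-2-en-1-yl]oxy}-3-iodo-5-methoxybenzaldehyde. The aryl radical made from it (photoredox reduction, or Bu3SnSnBu3 under light) would add 5-exo-trig to the internal alkene carbon, and TEMPO would trap the primary radical at C9. The product would be A4, (2S,3R)-7-methoxy-2-[3,5-dimethoxy-4-(triisopropylsilyloxy)phenyl]-3-[(2,2,6,6-tetramethylpiperidin-1-yl)oxymethyl]-2,3-dihydro-1-benzofuran-5-carbaldehyde.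
- In its favour: the conditions are neutral, a C–C and a C–O bond are formed in one operation, and C5 already carries a carbonyl carbon. The side chain then needs only an olefination and a hydride reduction, which equals the Heck/reduction pair in step count, and it is the better plan in that no aryl bromide has to survive earlier palladium chemistry.
- Against it here: A3 is an aryl ether of a carbinol that is benzylic, allylic and para-oxygenated at once. Making it as one enantiomer by substitution invites ionisation, allylic transposition and racemisation.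
- C3 would be set under kinetic control by the C2 substituent with no chance of equilibration, so the trans preference is expected to be weaker than under the thermodynamic control of the chosen plan.
- TEMPO must trap the C9 radical but not the aryl radical, and the N–O bond of A4 must then be reduced in an extra step.
- Comparison: the structures reached are equally close to the target and the step counts are about equal. The source of absolute configuration and the diastereocontrol are both weaker than in the chosen plan.

Alternative 3: The cut is O1–C7a, the aryl C–O bond. The precursor would be A5, methyl 3-[(2R,3S)-1-(tert-butyldimethylsilyloxy)-3-hydroxy-3-[3,5-dimethoxy-4-(triisopropylsilyloxy)phenyl]propan-2-yl]-5-methoxy-4-(trifluoromethylsulfonyloxy)benzoate, made by the same kind of syn aldol. With Pd(OAc)2, t-BuXPhos and Cs2CO3, zerovalent palladium would add into the aryl triflate, the benzylic alkoxide would bind to divalent palladium, and C–O reductive elimination would give A6, methyl (2S,3R)-3-(tert-butyldimethylsilyloxymethyl)-7-methoxy-2-[3,5-dimethoxy-4-(triisopropylsilyloxy)phenyl]-2,3-dihydro-1-benzofuran-5-carboxylate.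
- In its favour: both centres are retained, so the syn aldol is converted into the trans ring without reliance on a thermodynamic preference or on a donor para to C2. On this point it is the better plan in principle. The aldol front end is shared, so the two plans are equal there.
- Against it here: a secondary benzylic alkoxide on divalent palladium is prone to β-hydride elimination. The triflate lies between two ortho substituents, which slows oxidative addition, and carbonate can cleave its S–O bond.
- The syn to anti ratio of the aldol now matters, because each carbinol epimer would give a different ring isomer.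
- An aryl bromide cannot be carried through, so C5 must be an ester, and turning it into the side chain takes about four steps where the chosen plan needs two. A silyl protection and a triflation are also added.
- Comparison: the key step is mechanistically riskier than an acid-promoted ionisation, and the route is some four or five steps longer.

Key step: step 9

Remark on the chemistry: locants follow 2,3-dihydro-1-benzofuran (O1, C2, C3, C3a, C4 to C7, C7a; C9 is the CH2O carbon on C3); ring A is the fused benzo ring and ring B the syringyl ring. A recheck of the descriptors gives (2S,3R)-trans for the target and (2R) for the carbon of the open-chain diol that becomes C3. The same carbon is S in the aldol adduct; the change is one of CIP ranking only. (4S)-4-Benzyl-1,3-oxazolidin-2-one, TosMIC, methyl acrylate and the silyl chlorides are taken as commercial.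

Step 1
Reactants: 1 5-bromo-2-hydroxy-3-methoxybenzaldehyde
Product: 2 2-(allyloxy)-5-bromo-3-methoxybenzaldehyde
Conditions: allyl bromide, K2CO3, DMF, rt
Reagents that add atoms: allyl bromide, C=CCBr
Why: Williamson O-alkylation of a phenoxide made acidic by the ortho formyl group. The allyl ether is stable to the alkoxide, hydroxide, boron and hydride reagents that follow and can be removed later without acid.

Step 2
Reactants: 2 2-(allyloxy)-5-bromo-3-methoxybenzaldehyde
Product: 4 2-[2-(allyloxy)-5-bromo-3-methoxyphenyl]acetonitrile, via N-formyl vinyl sulfone 3 (not isolated)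
Conditions: TosMIC, t-BuOK, DME, −40 °C; then MeOH, reflux
Reagents that add atoms: p-toluenesulfonylmethyl isocyanide (TosMIC), Cc1ccc(cc1)S(=O)(=O)C[N+]#[C-]
Why: van Leusen reductive cyanation: the TosMIC anion adds to the aldehyde and the adduct collapses through an oxazoline to 3; methoxide then removes the formyl group and the sulfinate, leaving the homologous nitrile. The cold first stage should suppress oxazole formation, and the aryl bromide and allyl ether are inert.

Step 3
Reactants: 4 2-[2-(allyloxy)-5-bromo-3-methoxyphenyl]acetonitrile
Product: 5 2-[2-(allyloxy)-5-bromo-3-methoxyphenyl]acetic acid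
Conditions: KOH, EtOH/H2O, reflux; then aq. HCl to pH 2
Reagents that add atoms: water, O
Why: Base hydrolysis of an arylacetonitrile through the primary amide. Aqueous hydroxide touches neither the aryl allyl ether nor the aryl bromide.

Step 4
Reactants: 5 2-[2-(allyloxy)-5-bromo-3-methoxyphenyl]acetic acid; 6 (4S)-4-benzyl-1,3-oxazolidin-2-one
Product: 8 (4S)-3-{2-[2-(allyloxy)-5-bromo-3-methoxyphenyl]acetyl}-4-benzyl-1,3-oxazolidin-2-one, via mixed pivalic anhydride 7 (not isolated)
Conditions: t-BuCOCl, Et3N, THF, −20 °C; then 6, LiCl, −20 °C → rt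
Reagents that add atoms: none
Why: N-acylation of the oxazolidinone through the mixed anhydride 7. LiCl with Et3N makes the oxazolidinone nucleophilic enough without a strong base, and the bulky tert-butyl carbonyl steers attack to the arylacetyl carbonyl.

Step 5
Reactants: 9 4-hydroxy-3,5-dimethoxybenzaldehyde (syringaldehyde)
Product: 10 3,5-dimethoxy-4-(triisopropylsilyloxy)benzaldehyde
Conditions: i-Pr3SiCl, imidazole, DMF, rt
Reagents that add atoms: triisopropylsilyl chloride, CC(C)[Si](Cl)(C(C)C)C(C)C
Why: Silylation of a phenol that the para formyl group makes acidic enough for imidazole despite the two flanking methoxy groups. The bulky silyl ether keeps the para oxygen electron-donating for step 9 and should survive hydride, zerovalent palladium, amine bases and the Lewis acid.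

Step 6
Reactants: 8 (4S)-3-{2-[2-(allyloxy)-5-bromo-3-methoxyphenyl]acetyl}-4-benzyl-1,3-oxazolidin-2-one; 10 3,5-dimethoxy-4-(triisopropylsilyloxy)benzaldehyde
Product: 13 (4S)-3-[(2S,3S)-2-[2-(allyloxy)-5-bromo-3-methoxyphenyl]-3-hydroxy-3-[3,5-dimethoxy-4-(triisopropylsilyloxy)phenyl]propanoyl]-4-benzyl-1,3-oxazolidin-2-one, via dibutylboron Z-enolate 11 (not isolated), via dibutylboron aldolate 12 (not isolated)
Conditions: Bu2BOTf, i-Pr2NEt, CH2Cl2, 0 °C; then 10, −78 → 0 °C; then pH 7 buffer (KH2PO4/K2HPO4), MeOH, H2O2, 0 °C
Reagents that add atoms: none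
Why: Evans syn aldol: soft enolisation gives the Z-enolate 11, which adds to the aldehyde through a chair (Zimmerman–Traxler) transition state on the face away from the benzyl group of the auxiliary. This fixes the α-carbon (the future C3) as S in 13; the carbinol centre (the future C2) is set as well but is not needed later. Oxidative work-up cleaves the boron aldolate 12.

Step 7
Reactants: 13 (4S)-3-[(2S,3S)-2-[2-(allyloxy)-5-bromo-3-methoxyphenyl]-3-hydroxy-3-[3,5-dimethoxy-4-(triisopropylsilyloxy)phenyl]propanoyl]-4-benzyl-1,3-oxazolidin-2-one
Product: 14 (1S,2R)-2-[2-(allyloxy)-5-bromo-3-methoxyphenyl]-1-[3,5-dimethoxy-4-(triisopropylsilyloxy)phenyl]propane-1,3-diol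
Conditions: LiBH4, MeOH (2 equiv), THF, 0 °C
Reagents that add atoms: none
Why: Reductive cleavage of the N-acyl oxazolidinone: hydride attacks the exocyclic carbonyl, assisted by the neighbouring hydroxyl, and releases the auxiliary 6 for recovery. Short reaction time at 0 °C should keep the benzylic stereocentre and hold back retro-aldol cleavage; the silyl ether, allyl ether and bromide are inert.

Step 8
Reactants: 14 (1S,2R)-2-[2-(allyloxy)-5-bromo-3-methoxyphenyl]-1-[3,5-dimethoxy-4-(triisopropylsilyloxy)phenyl]propane-1,3-diol
Product: 15 (1S,2R)-2-(5-bromo-2-hydroxy-3-methoxyphenyl)-1-[3,5-dimethoxy-4-(triisopropylsilyloxy)phenyl]propane-1,3-diol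
Conditions: Pd(PPh3)4 (5 mol %), morpholine, THF, rt
Reagents that add atoms: none
Why: Tsuji–Trost type deallylation: zerovalent palladium ionises the aryl allyl ether to a π-allyl complex that morpholine captures. At room temperature oxidative addition into the electron-rich aryl bromide should be far slower, and no acid reaches the benzylic carbinol before step 9.

Step 9
Reactants: 15 (1S,2R)-2-(5-bromo-2-hydroxy-3-methoxyphenyl)-1-[3,5-dimethoxy-4-(triisopropylsilyloxy)phenyl]propane-1,3-diol
Product: 17 [(2S,3R)-5-bromo-7-methoxy-2-[3,5-dimethoxy-4-(triisopropylsilyloxy)phenyl]-2,3-dihydro-1-benzofuran-3-yl]methanol, via benzylic cation 16 (not isolated)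
Conditions: BF3·OEt2 (0.3 equiv), CH2Cl2 (0.01 M), −40 → 0 °C; then aq. NaHCO3
Reagents that add atoms: none
Why: BF3 (or the Brønsted acid it forms with the first water released) complexes the benzylic hydroxyl of 15 and water leaves, giving cation 16, whose charge is spread over ring B onto the para silyloxy oxygen and is supported by the two flanking methoxy groups (a silylated para-quinone methide). The ring A phenol oxygen adds to this carbon and forms O1–C2; the ring O1–C2–C3–C3a–C7a closes in the 5-exo-trig mode, the cationic π bond lying outside the new ring. The closest known reaction type is the acid-mediated cyclodehydration of 1,2-diaryl-1,3-propanediols carrying an ortho phenol to trans-2-aryl-2,3-dihydrobenzofurans, the laboratory counterpart of phenylcoumaran formation from quinone methides. The one new stereocentre, C2, is controlled by the existing C3 centre: in the planar cation ring B turns away from the hydroxymethyl group on C3, and because the benzylic C–O bond of 17 can ionise again under the same acid, any cis isomer should drain into the more stable trans one, (2S,3R). The C1 configuration of 15 is erased in 16, so the syn to anti ratio of the aldol is of no consequence, while C3 is never part of the cation and should keep its configuration. The step needs chemoselectivity among three oxygen nucleophiles and against loss of a proton or of formaldehyde from 16: the primary hydroxyl could only close an oxetane, high dilution holds back intermolecular capture, and low temperature with substoichiometric acid favours the fast intramolecular capture over elimination and fragmentation. The aryl bromide and the hindered aryl silyl ether are expected to be inert.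

Step 10
Reactants: 17 [(2S,3R)-5-bromo-7-methoxy-2-[3,5-dimethoxy-4-(triisopropylsilyloxy)phenyl]-2,3-dihydro-1-benzofuran-3-yl]methanol
Product: 18 methyl (2E)-3-[(2S,3R)-3-(hydroxymethyl)-7-methoxy-2-[3,5-dimethoxy-4-(triisopropylsilyloxy)phenyl]-2,3-dihydro-1-benzofuran-5-yl]prop-2-enoate
Conditions: methyl acrylate, Pd(OAc)2 (5 mol %), P(o-tol)3 (10 mol %), Et3N, DMF, 100 °C
Reagents that add atoms: methyl acrylate, C=CC(=O)OC
Why: Heck reaction: oxidative addition of the aryl bromide, syn insertion of the acrylate and syn β-hydride elimination should give the E-cinnamate. The free primary alcohol is tolerated, and with the ring B phenol silylated the amine base cannot open the heterocycle through a quinone methide.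

Step 11
Reactants: 18 methyl (2E)-3-[(2S,3R)-3-(hydroxymethyl)-7-methoxy-2-[3,5-dimethoxy-4-(triisopropylsilyloxy)phenyl]-2,3-dihydro-1-benzofuran-5-yl]prop-2-enoate
Product: 19 (2E)-3-[(2S,3R)-3-(hydroxymethyl)-7-methoxy-2-[3,5-dimethoxy-4-(triisopropylsilyloxy)phenyl]-2,3-dihydro-1-benzofuran-5-yl]prop-2-en-1-ol
Conditions: i-Bu2AlH (5 equiv), CH2Cl2, −78 °C; then aq. potassium sodium tartrate
Reagents that add atoms: none
Why: 1,2-Reduction of an α,β-unsaturated ester by i-Bu2AlH at low temperature gives the allylic alcohol without conjugate reduction. The excess allows for the free hydroxyl, and neither stereocentre is touched.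

Step 12
Reactants: 20 4-hydroxybenzoic acid
Product: 22 4-(tert-butyldimethylsilyloxy)benzoic acid, via bis-silylated benzoate 21 (not isolated)
Conditions: t-BuMe2SiCl (2.3 equiv), imidazole, DMF, rt; then AcOH, THF/H2O, rt
Reagents that add atoms: tert-butyldimethylsilyl chloride, CC(C)(C)[Si](C)(C)Cl
Why: Exhaustive silylation gives the silyl ester and silyl ether 21. Silyl esters hydrolyse far faster than aryl silyl ethers, so dilute aqueous acetic acid should free only the carboxylic acid.

Step 13
Reactants: 19 (2E)-3-[(2S,3R)-3-(hydroxymethyl)-7-methoxy-2-[3,5-dimethoxy-4-(triisopropylsilyloxy)phenyl]-2,3-dihydro-1-benzofuran-5-yl]prop-2-en-1-ol; 22 4-(tert-butyldimethylsilyloxy)benzoic acid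
Product: 23 [(2S,3R)-5-[(1E)-3-[4-(tert-butyldimethylsilyloxy)benzoyloxy]prop-1-en-1-yl]-7-methoxy-2-[3,5-dimethoxy-4-(triisopropylsilyloxy)phenyl]-2,3-dihydro-1-benzofuran-3-yl]methyl 4-(tert-butyldimethylsilyloxy)benzoate
Conditions: 22 (2.6 equiv), EDC·HCl, DMAP, CH2Cl2, 0 °C → rt
Reagents that add atoms: none
Why: Steglich esterification: the carbodiimide activates 22 and DMAP passes the acyl group to both primary hydroxyls, the only free hydroxyls in 19. The medium is not acidic, so the electron-rich allylic alcohol should not ionise.

Step 14
Reactants: 23 [(2S,3R)-5-[(1E)-3-[4-(tert-butyldimethylsilyloxy)benzoyloxy]prop-1-en-1-yl]-7-methoxy-2-[3,5-dimethoxy-4-(triisopropylsilyloxy)phenyl]-2,3-dihydro-1-benzofuran-3-yl]methyl 4-(tert-butyldimethylsilyloxy)benzoate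
Product: 24 [(2S,3R)-2-(4-hydroxy-3,5-dimethoxyphenyl)-5-[(1E)-3-(4-hydroxybenzoyloxy)prop-1-en-1-yl]-7-methoxy-2,3-dihydro-1-benzofuran-3-yl]methyl 4-hydroxybenzoate (quiquesetinerviusin B)
Conditions: Bu4NF, AcOH (1:1, 3.6 equiv), THF, 0 °C → rt
Reagents that add atoms: none
Why: Fluoride cleaves the three aryl O–Si bonds, which are far more labile to fluoride than the two esters are to the buffered medium. Acetic acid protonates the phenoxides as they form, so that acyl transfer and reopening of the heterocycle through a quinone methide are held back.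

Compound list

1 | 5-bromo-2-hydroxy-3-methoxybenzaldehyde | COc1cc(Br)cc(C=O)c1O | starting material
2 | 2-(allyloxy)-5-bromo-3-methoxybenzaldehyde | COc1cc(Br)cc(C=O)c1OCC=C | intermediate
3 | N-{2-[2-(allyloxy)-5-bromo-3-methoxyphenyl]-1-(4-methylphenylsulfonyl)ethenyl}formamide (N-formyl vinyl sulfone, formed in the flask, alkene geometry not defined) | COc1cc(Br)cc(C=C(NC=O)S(=O)(=O)c2ccc(C)cc2)c1OCC=C | intermediate
4 | 2-[2-(allyloxy)-5-bromo-3-methoxyphenyl]acetonitrile | COc1cc(Br)cc(CC#N)c1OCC=C | intermediate
5 | 2-[2-(allyloxy)-5-bromo-3-methoxyphenyl]acetic acid | COc1cc(Br)cc(CC(=O)O)c1OCC=C | intermediate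
6 | (4S)-4-benzyl-1,3-oxazolidin-2-one | O=C1N[C@@H](Cc2ccccc2)CO1 | starting material
7 | 2-[2-(allyloxy)-5-bromo-3-methoxyphenyl]acetic 2,2-dimethylpropanoic anhydride (mixed pivalic anhydride, formed in the flask) | COc1cc(Br)cc(CC(=O)OC(=O)C(C)(C)C)c1OCC=C | intermediate
8 | (4S)-3-{2-[2-(allyloxy)-5-bromo-3-methoxyphenyl]acetyl}-4-benzyl-1,3-oxazolidin-2-one | O=C1OC[C@H](Cc2ccccc2)N1C(=O)Cc1cc(Br)cc(OC)c1OCC=C | intermediate
9 | 4-hydroxy-3,5-dimethoxybenzaldehyde (syringaldehyde) | COc1cc(C=O)cc(OC)c1O | starting material
10 | 3,5-dimethoxy-4-(triisopropylsilyloxy)benzaldehyde | COc1cc(C=O)cc(OC)c1O[Si](C(C)C)(C(C)C)C(C)C | intermediate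
11 | (4S)-3-[(1Z)-2-[2-(allyloxy)-5-bromo-3-methoxyphenyl]-1-(dibutylboryloxy)ethenyl]-4-benzyl-1,3-oxazolidin-2-one (dibutylboron Z-enolate, formed in the flask) | CCCCB(CCCC)O/C(=C\c1cc(Br)cc(OC)c1OCC=C)N1[C@@H](Cc2ccccc2)COC1=O | intermediate
12 | (4S)-3-[(2S,3S)-2-[2-(allyloxy)-5-bromo-3-methoxyphenyl]-3-(dibutylboryloxy)-3-[3,5-dimethoxy-4-(triisopropylsilyloxy)phenyl]propanoyl]-4-benzyl-1,3-oxazolidin-2-one (dibutylboron aldolate, formed in the flask) | O=C1OC[C@H](Cc2ccccc2)N1C(=O)[C@@H](c1cc(Br)cc(OC)c1OCC=C)[C@H](OB(CCCC)CCCC)c1cc(OC)c(O[Si](C(C)C)(C(C)C)C(C)C)c(OC)c1 | intermediate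
13 | (4S)-3-[(2S,3S)-2-[2-(allyloxy)-5-bromo-3-methoxyphenyl]-3-hydroxy-3-[3,5-dimethoxy-4-(triisopropylsilyloxy)phenyl]propanoyl]-4-benzyl-1,3-oxazolidin-2-one | O=C1OC[C@H](Cc2ccccc2)N1C(=O)[C@@H](c1cc(Br)cc(OC)c1OCC=C)[C@H](O)c1cc(OC)c(O[Si](C(C)C)(C(C)C)C(C)C)c(OC)c1 | intermediate
14 | (1S,2R)-2-[2-(allyloxy)-5-bromo-3-methoxyphenyl]-1-[3,5-dimethoxy-4-(triisopropylsilyloxy)phenyl]propane-1,3-diol | COc1cc([C@@H](O)[C@@H](CO)c2cc(Br)cc(OC)c2OCC=C)cc(OC)c1O[Si](C(C)C)(C(C)C)C(C)C | intermediate
15 | (1S,2R)-2-(5-bromo-2-hydroxy-3-methoxyphenyl)-1-[3,5-dimethoxy-4-(triisopropylsilyloxy)phenyl]propane-1,3-diol | COc1cc([C@@H](O)[C@@H](CO)c2cc(Br)cc(OC)c2O)cc(OC)c1O[Si](C(C)C)(C(C)C)C(C)C | intermediate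
16 | (2R)-2-(5-bromo-2-hydroxy-3-methoxyphenyl)-3-hydroxy-1-[3,5-dimethoxy-4-(triisopropylsilyloxy)phenyl]propan-1-ylium (benzylic cation, formed in the flask) | COc1cc([CH+][C@@H](CO)c2cc(Br)cc(OC)c2O)cc(OC)c1O[Si](C(C)C)(C(C)C)C(C)C | intermediate
17 | [(2S,3R)-5-bromo-7-methoxy-2-[3,5-dimethoxy-4-(triisopropylsilyloxy)phenyl]-2,3-dihydro-1-benzofuran-3-yl]methanol | COc1cc([C@H]2Oc3c(OC)cc(Br)cc3[C@@H]2CO)cc(OC)c1O[Si](C(C)C)(C(C)C)C(C)C | intermediate
18 | methyl (2E)-3-[(2S,3R)-3-(hydroxymethyl)-7-methoxy-2-[3,5-dimethoxy-4-(triisopropylsilyloxy)phenyl]-2,3-dihydro-1-benzofuran-5-yl]prop-2-enoate | COc1cc([C@H]2Oc3c(OC)cc(/C=C/C(=O)OC)cc3[C@@H]2CO)cc(OC)c1O[Si](C(C)C)(C(C)C)C(C)C | intermediate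
19 | (2E)-3-[(2S,3R)-3-(hydroxymethyl)-7-methoxy-2-[3,5-dimethoxy-4-(triisopropylsilyloxy)phenyl]-2,3-dihydro-1-benzofuran-5-yl]prop-2-en-1-ol | COc1cc([C@H]2Oc3c(OC)cc(/C=C/CO)cc3[C@@H]2CO)cc(OC)c1O[Si](C(C)C)(C(C)C)C(C)C | intermediate
20 | 4-hydroxybenzoic acid | O=C(O)c1ccc(O)cc1 | starting material
21 | tert-butyldimethylsilyl 4-(tert-butyldimethylsilyloxy)benzoate (formed in the flask) | CC(C)(C)[Si](C)(C)OC(=O)c1ccc(O[Si](C)(C)C(C)(C)C)cc1 | intermediate
22 | 4-(tert-butyldimethylsilyloxy)benzoic acid | CC(C)(C)[Si](C)(C)Oc1ccc(C(=O)O)cc1 | intermediate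
23 | [(2S,3R)-5-[(1E)-3-[4-(tert-butyldimethylsilyloxy)benzoyloxy]prop-1-en-1-yl]-7-methoxy-2-[3,5-dimethoxy-4-(triisopropylsilyloxy)phenyl]-2,3-dihydro-1-benzofuran-3-yl]methyl 4-(tert-butyldimethylsilyloxy)benzoate | COc1cc([C@H]2Oc3c(OC)cc(/C=C/COC(=O)c4ccc(O[Si](C)(C)C(C)(C)C)cc4)cc3[C@@H]2COC(=O)c2ccc(O[Si](C)(C)C(C)(C)C)cc2)cc(OC)c1O[Si](C(C)C)(C(C)C)C(C)C | intermediate
24 | [(2S,3R)-2-(4-hydroxy-3,5-dimethoxyphenyl)-5-[(1E)-3-(4-hydroxybenzoyloxy)prop-1-en-1-yl]-7-methoxy-2,3-dihydro-1-benzofuran-3-yl]methyl 4-hydroxybenzoate (quiquesetinerviusin B) | COc1cc([C@H]2Oc3c(OC)cc(/C=C/COC(=O)c4ccc(O)cc4)cc3[C@@H]2COC(=O)c2ccc(O)cc2)cc(OC)c1O | target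

Total step count: 14. Longest linear sequence: 12 steps (steps 1 to 4, 6 to 11, 13 and 14, from 1 to 24); steps 5 and 12 are one-step side branches.

Steps least certain to work

Step 9 (key step). The most likely failure is fragmentation or elimination competing with ring closure. A cation next to a carbon that carries a free CH2OH can expel formaldehyde in a retro-Prins sense, or lose the C3 proton. Either would destroy or scramble the only auxiliary-derived stereocentre and leave stilbene-type material. Partial loss of the silyl group under the Lewis acid and incomplete cis to trans equilibration are lesser risks. Fallback: mask the primary hydroxyl as an ester before the ring is closed, so that the cation has no free 1,3-diol to fragment. It sets out from 14.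
- Pivaloyl chloride and pyridine (CH2Cl2, 0 °C) should acylate only the primary hydroxyl and give (2R,3S)-2-[2-(allyloxy)-5-bromo-3-methoxyphenyl]-3-hydroxy-3-[3,5-dimethoxy-4-(triisopropylsilyloxy)phenyl]propyl 2,2-dimethylpropanoate F1.
- Pd(PPh3)4 with morpholine then frees the phenol, giving (2R,3S)-2-(5-bromo-2-hydroxy-3-methoxyphenyl)-3-hydroxy-3-[3,5-dimethoxy-4-(triisopropylsilyloxy)phenyl]propyl 2,2-dimethylpropanoate F2.
- The acid treatment of step 9 should close the ring to [(2S,3R)-5-bromo-7-methoxy-2-[3,5-dimethoxy-4-(triisopropylsilyloxy)phenyl]-2,3-dihydro-1-benzofuran-3-yl]methyl 2,2-dimethylpropanoate F3. An acyloxy oxygen is too poor a donor to expel formaldehyde.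
- The Heck conditions of step 10 give methyl (2E)-3-[(2S,3R)-3-[(2,2-dimethylpropanoyloxy)methyl]-7-methoxy-2-[3,5-dimethoxy-4-(triisopropylsilyloxy)phenyl]-2,3-dihydro-1-benzofuran-5-yl]prop-2-enoate F4.
- i-Bu2AlH then reduces the acrylate and cleaves the pivalate in one operation, so the fallback comes back to the route at 19 at the cost of one extra step.

Step 2. The first-stage adduct may collapse to an oxazole, or the hindered ortho-substituted aldehyde may add the TosMIC anion sluggishly, so that base-induced side reactions of the aldehyde take over; deformylation in the second stage may also stall. Fallback by Wittig homologation, setting out from 2. Ph3P=CHOMe (from (methoxymethyl)triphenylphosphonium chloride and t-BuOK, THF, 0 °C) should give 2-(allyloxy)-5-bromo-1-methoxy-3-(2-methoxyethenyl)benzene F5 as a mixture of alkene isomers. Aqueous HCl in THF hydrolyses the enol ether to 2-[2-(allyloxy)-5-bromo-3-methoxyphenyl]acetaldehyde F6. Pinnick oxidation (NaClO2, NaH2PO4, 2-methyl-2-butene, t-BuOH/H2O) then gives the acid, so the fallback comes back to the route at 5, one step longer than steps 2 and 3 together.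

Step 7. The alkoxide formed from the free β-hydroxyl can trigger retro-aldol cleavage. The α-carbon is benzylic and next to an imide, so it can epimerise under basic hydride conditions; hydride may also attack the ring carbonyl of the auxiliary. Fallback: silylate the carbinol first, setting out from 13.
- Et3SiOTf and 2,6-lutidine (CH2Cl2, −78 °C) give (4S)-3-[(2S,3S)-2-[2-(allyloxy)-5-bromo-3-methoxyphenyl]-3-[3,5-dimethoxy-4-(triisopropylsilyloxy)phenyl]-3-(triethylsilyloxy)propanoyl]-4-benzyl-1,3-oxazolidin-2-one F7, which can no longer undergo retro-aldol cleavage.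
- LiBH4 gives (2R,3S)-2-[2-(allyloxy)-5-bromo-3-methoxyphenyl]-3-[3,5-dimethoxy-4-(triisopropylsilyloxy)phenyl]-3-(triethylsilyloxy)propan-1-ol F8.
- Pd(PPh3)4 with morpholine gives (2R,3S)-2-(5-bromo-2-hydroxy-3-methoxyphenyl)-3-[3,5-dimethoxy-4-(triisopropylsilyloxy)phenyl]-3-(triethylsilyloxy)propan-1-ol F9.
- BF3·OEt2 ionises the benzylic silyl ether just as it does the alcohol, so the ring closes and the fallback comes back to the route at 17, one step longer.

Step 10. Oxidative addition into the electron-rich bromide is slow, so the catalyst may decompose before conversion is complete; reductive loss of bromine and slow addition of the free alcohol to the acrylate are further drains. Fallback by Suzuki–Miyaura coupling, setting out from 17: (E)-3-(4,4,5,5-tetramethyl-1,3,2-dioxaborolan-2-yl)prop-2-en-1-ol, Pd(dppf)Cl2 and K3PO4 in dioxane/H2O at 80 °C should install the hydroxypropenyl chain directly. The fallback comes back to the route at 19, makes no new compound, and bypasses steps 10 and 11.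

Step 14. Once the phenols are freed in a fluoride medium, phenoxide can transfer or cleave an ester, and the free ring B phenoxide can reopen the heterocycle through a quinone methide; the hindered silyl group on ring B may also come off slowly and prolong the exposure. Fallback: reverse the order so that no ester is present when fluoride is used, setting out from 19. Bu4NF in THF removes the ring B silyl group and gives 4-[(2S,3R)-3-(hydroxymethyl)-5-[(1E)-3-hydroxyprop-1-en-1-yl]-7-methoxy-2,3-dihydro-1-benzofuran-2-yl]-2,6-dimethoxyphenol F10. A double Mitsunobu esterification with unprotected 20 (PPh3, diisopropyl azodicarboxylate, THF, 0 °C) should then acylate the two primary alcohols selectively, because the carboxylic acid is far more acidic than any of the phenols. The fallback comes back to the route at 24 and makes steps 12 to 14 unnecessary.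

## Further compounds

F1 | step 9 | (2R,3S)-2-[2-(allyloxy)-5-bromo-3-methoxyphenyl]-3-hydroxy-3-[3,5-dimethoxy-4-(triisopropylsilyloxy)phenyl]propyl 2,2-dimethylpropanoate | COc1cc([C@@H](O)[C@@H](COC(=O)C(C)(C)C)c2cc(Br)cc(OC)c2OCC=C)cc(OC)c1O[Si](C(C)C)(C(C)C)C(C)C
F2 | step 9 | (2R,3S)-2-(5-bromo-2-hydroxy-3-methoxyphenyl)-3-hydroxy-3-[3,5-dimethoxy-4-(triisopropylsilyloxy)phenyl]propyl 2,2-dimethylpropanoate | COc1cc([C@@H](O)[C@@H](COC(=O)C(C)(C)C)c2cc(Br)cc(OC)c2O)cc(OC)c1O[Si](C(C)C)(C(C)C)C(C)C
F3 | step 9 | [(2S,3R)-5-bromo-7-methoxy-2-[3,5-dimethoxy-4-(triisopropylsilyloxy)phenyl]-2,3-dihydro-1-benzofuran-3-yl]methyl 2,2-dimethylpropanoate | COc1cc([C@H]2Oc3c(OC)cc(Br)cc3[C@@H]2COC(=O)C(C)(C)C)cc(OC)c1O[Si](C(C)C)(C(C)C)C(C)C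
F4 | step 9 | methyl (2E)-3-[(2S,3R)-3-[(2,2-dimethylpropanoyloxy)methyl]-7-methoxy-2-[3,5-dimethoxy-4-(triisopropylsilyloxy)phenyl]-2,3-dihydro-1-benzofuran-5-yl]prop-2-enoate | COc1cc([C@H]2Oc3c(OC)cc(/C=C/C(=O)OC)cc3[C@@H]2COC(=O)C(C)(C)C)cc(OC)c1O[Si](C(C)C)(C(C)C)C(C)C
F5 | step 2 | 2-(allyloxy)-5-bromo-1-methoxy-3-(2-methoxyethenyl)benzene (mixture of alkene isomers) | COc1cc(Br)cc(C=COC)c1OCC=C
F6 | step 2 | 2-[2-(allyloxy)-5-bromo-3-methoxyphenyl]acetaldehyde | COc1cc(Br)cc(CC=O)c1OCC=C
F7 | step 7 | (4S)-3-[(2S,3S)-2-[2-(allyloxy)-5-bromo-3-methoxyphenyl]-3-[3,5-dimethoxy-4-(triisopropylsilyloxy)phenyl]-3-(triethylsilyloxy)propanoyl]-4-benzyl-1,3-oxazolidin-2-one | O=C1OC[C@H](Cc2ccccc2)N1C(=O)[C@@H](c1cc(Br)cc(OC)c1OCC=C)[C@H](O[Si](CC)(CC)CC)c1cc(OC)c(O[Si](C(C)C)(C(C)C)C(C)C)c(OC)c1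
F8 | step 7 | (2R,3S)-2-[2-(allyloxy)-5-bromo-3-methoxyphenyl]-3-[3,5-dimethoxy-4-(triisopropylsilyloxy)phenyl]-3-(triethylsilyloxy)propan-1-ol | COc1cc([C@@H](O[Si](CC)(CC)CC)[C@@H](CO)c2cc(Br)cc(OC)c2OCC=C)cc(OC)c1O[Si](C(C)C)(C(C)C)C(C)C
F9 | step 7 | (2R,3S)-2-(5-bromo-2-hydroxy-3-methoxyphenyl)-3-[3,5-dimethoxy-4-(triisopropylsilyloxy)phenyl]-3-(triethylsilyloxy)propan-1-ol | COc1cc([C@@H](O[Si](CC)(CC)CC)[C@@H](CO)c2cc(Br)cc(OC)c2O)cc(OC)c1O[Si](C(C)C)(C(C)C)C(C)C
F0 | step 10 | none | none
F10 | step 14 | 4-[(2S,3R)-3-(hydroxymethyl)-5-[(1E)-3-hydroxyprop-1-en-1-yl]-7-methoxy-2,3-dihydro-1-benzofuran-2-yl]-2,6-dimethoxyphenol | COc1cc([C@H]2Oc3c(OC)cc(/C=C/CO)cc3[C@@H]2CO)cc(OC)c1O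
A1 | alternative 1 | (2S)-6-bromo-8-methoxy-2-[3,5-dimethoxy-4-(methylsulfonyloxy)phenyl]chroman-4-one | COc1cc([C@@H]2CC(=O)c3cc(Br)cc(OC)c3O2)cc(OC)c1OS(C)(=O)=O
A2 | alternative 1 | methyl (2S,3S)-5-bromo-7-methoxy-2-[3,5-dimethoxy-4-(methylsulfonyloxy)phenyl]-2,3-dihydro-1-benzofuran-3-carboxylate | COc1cc([C@H]2Oc3c(OC)cc(Br)cc3[C@@H]2C(=O)OC)cc(OC)c1OS(C)(=O)=O
A3 | alternative 2 | 4-{[(1S)-1-[3,5-dimethoxy-4-(triisopropylsilyloxy)phenyl]prop-2-en-1-yl]oxy}-3-iodo-5-methoxybenzaldehyde | COc1cc([C@H](C=C)Oc2c(I)cc(C=O)cc2OC)cc(OC)c1O[Si](C(C)C)(C(C)C)C(C)C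
A4 | alternative 2 | (2S,3R)-7-methoxy-2-[3,5-dimethoxy-4-(triisopropylsilyloxy)phenyl]-3-[(2,2,6,6-tetramethylpiperidin-1-yl)oxymethyl]-2,3-dihydro-1-benzofuran-5-carbaldehyde | COc1cc([C@H]2Oc3c(OC)cc(C=O)cc3[C@@H]2CON4C(C)(C)CCCC4(C)C)cc(OC)c1O[Si](C(C)C)(C(C)C)C(C)C
A5 | alternative 3 | methyl 3-[(2R,3S)-1-(tert-butyldimethylsilyloxy)-3-hydroxy-3-[3,5-dimethoxy-4-(triisopropylsilyloxy)phenyl]propan-2-yl]-5-methoxy-4-(trifluoromethylsulfonyloxy)benzoate | COC(=O)c1cc(OC)c(OS(=O)(=O)C(F)(F)F)c(c1)[C@H](CO[Si](C)(C)C(C)(C)C)[C@H](O)c1cc(OC)c(O[Si](C(C)C)(C(C)C)C(C)C)c(OC)c1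
A6 | alternative 3 | methyl (2S,3R)-3-(tert-butyldimethylsilyloxymethyl)-7-methoxy-2-[3,5-dimethoxy-4-(triisopropylsilyloxy)phenyl]-2,3-dihydro-1-benzofuran-5-carboxylate | COc1cc([C@H]2Oc3c(OC)cc(C(=O)OC)cc3[C@@H]2CO[Si](C)(C)C(C)(C)C)cc(OC)c1O[Si](C(C)C)(C(C)C)C(C)C
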